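The route rests on cutting the C2–C3 bond of the central 3-acyloxybutanoate. C2 is the methylene α to an ester carbonyl. C3 is the carbinol carbon bearing CH3, H and the ester oxygen of the 3,4-dihydroxybutanoyl group. The key step exploits this acyclic pair: C3 is an oxygen-stabilised radical site with a nickel-binding acyl C=O beside it, and C2 is a Reformatsky carbon; the arene is a bystander. A chiral nickel catalyst couples the zinc enolate of the complete resorcylate iodoacetate with the epimeric 1-chloroethyl ester of (R)-3,4-bis(benzyloxy)butanoic acid. One operation joins both halves, keeps every ester linkage and sets the last stereocentre stereoconvergently. Five benzyl groups then fall in one neutral hydrogenolysis.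

Key step: step 13

Assumption: which enantiomer of the bis(oxazoline) ligand gives the R configuration at the new centre cannot be derived on paper. The (S,S) ligand is written, the choice is to be confirmed on a model pair (1-chloroethyl butanoate and the zinc reagent of isopropyl iodoacetate), and the mirror-image ligand is equally available.

Step 1
Reactants: 1 (R)-benzyl glycidyl ether
Product: 2 (R)-1-(benzyloxy)pent-4-en-2-ol
Conditions: vinylMgBr, CuI (10 mol %), THF, −40 → −10 °C; aqueous work-up
Reagents that add atoms: vinylmagnesium bromide, C=C[Mg]Br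
Why: Copper-catalysed Grignard opening of a terminal epoxide (SN2 at the unsubstituted CH2) leaves the C–O stereocentre of 1 untouched, so 2 keeps the R configuration that becomes C3 of the dihydroxybutanoyl unit.

Step 2
Reactants: 2 (R)-1-(benzyloxy)pent-4-en-2-ol
Product: 3 (R)-4,5-bis(benzyloxy)pent-1-ene
Conditions: NaH, BnBr, Bu4NI (cat.), THF, 0 °C → rt
Reagents that add atoms: benzyl bromide, BrCc1ccccc1
Why: Williamson ether synthesis on the sodium alkoxide does not touch the stereocentre and installs the second hydrogenolysable group.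

Step 3
Reactants: 3 (R)-4,5-bis(benzyloxy)pent-1-ene
Product: 5 (R)-3,4-bis(benzyloxy)butanoic acid, via bis(benzyloxy)butanal 4 (not isolated)
Conditions: OsO4 (1 mol %), Oxone, DMF, rt
Reagents that add atoms: Oxone (active part potassium peroxymonosulfate), [K+].[O-]S(=O)(=O)OO
Why: Osmium-catalysed oxidative cleavage of a terminal alkene with Oxone takes the C=C through the aldehyde to the acid in one flask, removes one carbon and leaves the benzyl ethers and the β-stereocentre alone.

Step 4
Reactants: 5 (R)-3,4-bis(benzyloxy)butanoic acid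
Product: 6 vinyl (R)-3,4-bis(benzyloxy)butanoate
Conditions: vinyl acetate (solvent), Pd(OAc)2 (5 mol %), KOH (10 mol %), rt
Reagents that add atoms: vinyl acetate, C=COC(C)=O
Why: Palladium(II)-catalysed transvinylation exchanges the acyl group of vinyl acetate for that of 5 under nearly neutral conditions, and the large excess of vinyl acetate drives the equilibrium.

Step 5
Reactants: 6 vinyl (R)-3,4-bis(benzyloxy)butanoate
Product: 7 (1RS)-1-chloroethyl (3R)-3,4-bis(benzyloxy)butanoate (both epimers at the C–Cl carbon)
Conditions: HCl (4 M in dioxane), CH2Cl2, 0 °C; evaporation, used crude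
Reagents that add atoms: hydrogen chloride, Cl
Why: Markovnikov hydrochlorination of an enol ester: protonation of the terminal CH2 gives the acyloxy-stabilised cation that chloride traps, and the new C–Cl centre is formed without control on purpose, since step 13 erases it.

Step 6
Reactants: 8 1,3-bis(benzyloxy)-5-bromobenzene; 9 (R)-propylene oxide
Product: 11 (R)-1-[3,5-bis(benzyloxy)phenyl]propan-2-ol, via arylmagnesium bromide 10 (not isolated)
Conditions: Mg, I2 (cat.), THF, reflux; then CuI (10 mol %), 9, −30 → 0 °C; aqueous work-up
Reagents that add atoms: none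
Why: Grignard formation and copper-catalysed SN2 opening of the epoxide at its CH2 give the homobenzylic alcohol with the stereocentre of 9 retained as R.

Step 7
Reactants: 11 (R)-1-[3,5-bis(benzyloxy)phenyl]propan-2-ol
Product: 12 (R)-1-[3,5-bis(benzyloxy)phenyl]propan-2-yl chloroacetate
Conditions: ClCH2COCl, pyridine, CH2Cl2, 0 °C
Reagents that add atoms: chloroacetyl chloride, ClCC(=O)Cl
Why: Acylation of a secondary alcohol with an acid chloride keeps the configuration at carbon, and the chloroacetate serves both as protecting group for the next four steps and as the latent Reformatsky carbon.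

Step 8
Reactants: 12 (R)-1-[3,5-bis(benzyloxy)phenyl]propan-2-yl chloroacetate
Product: 14 (R)-1-[3,5-bis(benzyloxy)-2-formylphenyl]propan-2-yl chloroacetate, via aryl iminium chloride 13 (not isolated)
Conditions: POCl3, DMF, 0 → 50 °C; then ice/H2O
Reagents that add atoms: N,N-dimethylformamide (formyl carbon), CN(C)C=O; water (aldehyde oxygen), O
Why: Vilsmeier–Haack formylation attacks the ring carbon next to the side chain, ortho to one and para to the other benzyloxy group, in preference to the crowded carbon between both benzyloxy groups, and hydrolysis of the iminium salt gives the aldehyde.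

Step 9
Reactants: 14 (R)-1-[3,5-bis(benzyloxy)-2-formylphenyl]propan-2-yl chloroacetate
Product: 15 2,4-bis(benzyloxy)-6-{(2R)-2-[(chloroacetyl)oxy]propyl}benzoic acid
Conditions: NaClO2, NaH2PO4, 2-methyl-2-butene, t-BuOH/THF/H2O, rt
Reagents that add atoms: sodium chlorite, [Na+].[O-]Cl=O
Why: Pinnick oxidation converts the aldehyde to the acid at buffered pH, and the alkene scavenger intercepts hypochlorous acid before it chlorinates the electron-rich ring.

Step 10
Reactants: 16 (R)-3-hydroxybutanoic acid
Product: 17 benzyl (R)-3-hydroxybutanoate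
Conditions: BnBr, KHCO3, DMF, rt
Reagents that add atoms: benzyl bromide, BrCc1ccccc1
Why: O-alkylation of the carboxylate with benzyl bromide (SN2) esterifies the acid without touching the free hydroxyl group or its stereocentre.

Step 11
Reactants: 15 2,4-bis(benzyloxy)-6-{(2R)-2-[(chloroacetyl)oxy]propyl}benzoic acid; 17 benzyl (R)-3-hydroxybutanoate
Product: 18 (2S)-4-(benzyloxy)-4-oxobutan-2-yl 2,4-bis(benzyloxy)-6-{(2R)-2-[(chloroacetyl)oxy]propyl}benzoate
Conditions: PPh3, DIAD (premixed, 0 °C), then 17 and 15, toluene, 0 °C → rt
Reagents that add atoms: none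
Why: Mitsunobu esterification lets the hindered 2,6-disubstituted benzoate act as nucleophile rather than acyl donor and displaces the activated hydroxyl of 17 by SN2 with inversion, which turns the R alcohol into the S ester centre of the target.

Step 12
Reactants: 18 chloroacetate triester
Product: 19 (2S)-4-(benzyloxy)-4-oxobutan-2-yl 2,4-bis(benzyloxy)-6-{(2R)-2-[(iodoacetyl)oxy]propyl}benzoate
Conditions: NaI, acetone, rt, dark
Reagents that add atoms: sodium iodide, [Na+].[I-]
Why: Finkelstein exchange, driven by precipitation of sodium chloride from acetone, gives the iodoacetate into which zinc inserts under mild conditions.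

Step 13
Reactants: 19 iodoacetate triester; 7 (1RS)-1-chloroethyl (3R)-3,4-bis(benzyloxy)butanoate
Product: 21 pentabenzyl-protected target, via iodozinc enolate 20 (not isolated)
Conditions: Zn dust (TMSCl-activated), THF, rt; then 7 (slight excess), NiBr2·diglyme (10 mol %), (S,S)-Ph-BOX (13 mol %), THF/DMA, −10 → 0 °C
Reagents that add atoms: none
Why: Proposed new method: a ligated Ni(I) species abstracts the halogen from either epimer of 7 (chloride, or the iodide formed from it by exchange with the zinc iodide present) to give one planar 1-acyloxyethyl radical, the carbon-bound zinc enolate 20 hands its CH2 group to Ni(II), radical capture gives a dialkyl-Ni(III) complex, and reductive elimination forms the C2–C3 bond of the central butanoate. The closest known reaction type is the nickel/bis(oxazoline)-catalysed enantioconvergent alkyl–alkyl coupling of racemic 1-haloalkyl esters to esters of chiral dialkyl carbinols, where the alkyl-nickel partner comes from an olefin and a hydrosilane; new here is a Reformatsky reagent as that partner (so far used in nickel- and palladium-catalysed arylations), while the Ni(III) species with one α-carbonyl alkyl and one secondary alkyl ligand is the kind met in enantioconvergent Negishi couplings of α-halo carbonyl compounds. No ring is closed. The new C3 stereocentre (R) is set by the chiral ligand alone: both epimers of 7 converge on the same radical, the acyl C=O next to the radical carbon binds to nickel and fixes the face that bonds, and the resident stereocentres lie at least four atoms away. The step needs chemoselectivity among one C–I bond, one C–Cl bond and four ester groups: zinc inserts only into the activated C–I bond, the zinc enolate is too weak a base and nucleophile at or below 0 °C to attack esters or to start E1cB loss of carboxylate from the β-acyloxy ester units, and chloride rather than bromide in 7 holds down the uncatalysed, stereorandom substitution.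

Step 14
Reactants: 21 pentabenzyl-protected target
Product: 22 target
Conditions: H2 (1 atm), 10 % Pd/C, EtOAc/THF, rt
Reagents that add atoms: none
Why: Hydrogenolysis of two aryl benzyl ethers, two alkyl benzyl ethers and one benzyl ester frees all five OH groups at once without acid or base that could drive lactonisation of the 4-hydroxy ester or β-elimination, and the homobenzylic C–O bond is not cleaved.

Compound list
1 | (R)-benzyl glycidyl ether | C1[C@@H](O1)COCc2ccccc2 | starting material
2 | (R)-1-(benzyloxy)pent-4-en-2-ol | C=CC[C@@H](O)COCc1ccccc1 | intermediate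
3 | (R)-4,5-bis(benzyloxy)pent-1-ene | C=CC[C@@H](OCc1ccccc1)COCc1ccccc1 | intermediate
4 | (R)-3,4-bis(benzyloxy)butanal (not isolated) | O=CC[C@@H](OCc1ccccc1)COCc1ccccc1 | intermediate
5 | (R)-3,4-bis(benzyloxy)butanoic acid | OC(=O)C[C@@H](OCc1ccccc1)COCc1ccccc1 | intermediate
6 | vinyl (R)-3,4-bis(benzyloxy)butanoate | C=COC(=O)C[C@@H](OCc1ccccc1)COCc1ccccc1 | intermediate
7 | (1RS)-1-chloroethyl (3R)-3,4-bis(benzyloxy)butanoate | CC(Cl)OC(=O)C[C@@H](OCc1ccccc1)COCc1ccccc1 | intermediate
8 | 1,3-bis(benzyloxy)-5-bromobenzene | Brc1cc(OCc2ccccc2)cc(OCc2ccccc2)c1 | starting material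
9 | (R)-propylene oxide | C[C@@H]1CO1 | starting material
10 | 3,5-bis(benzyloxy)phenylmagnesium bromide (not isolated) | Br[Mg]c1cc(OCc2ccccc2)cc(OCc2ccccc2)c1 | intermediate
11 | (R)-1-[3,5-bis(benzyloxy)phenyl]propan-2-ol | C[C@@H](O)Cc1cc(OCc2ccccc2)cc(OCc2ccccc2)c1 | intermediate
12 | (R)-1-[3,5-bis(benzyloxy)phenyl]propan-2-yl chloroacetate | ClCC(=O)O[C@H](C)Cc1cc(OCc2ccccc2)cc(OCc2ccccc2)c1 | intermediate
13 | N,N-dimethyliminium chloride of aldehyde 14 (not isolated) | ClCC(=O)O[C@H](C)Cc1cc(OCc2ccccc2)cc(OCc2ccccc2)c1C=[N+](C)C.[Cl-] | intermediate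
14 | (R)-1-[3,5-bis(benzyloxy)-2-formylphenyl]propan-2-yl chloroacetate | ClCC(=O)O[C@H](C)Cc1cc(OCc2ccccc2)cc(OCc2ccccc2)c1C=O | intermediate
15 | 2,4-bis(benzyloxy)-6-{(2R)-2-[(chloroacetyl)oxy]propyl}benzoic acid | ClCC(=O)O[C@H](C)Cc1cc(OCc2ccccc2)cc(OCc2ccccc2)c1C(=O)O | intermediate
16 | (R)-3-hydroxybutanoic acid | C[C@@H](O)CC(=O)O | starting material
17 | benzyl (R)-3-hydroxybutanoate | C[C@@H](O)CC(=O)OCc1ccccc1 | intermediate
18 | (2S)-4-(benzyloxy)-4-oxobutan-2-yl 2,4-bis(benzyloxy)-6-{(2R)-2-[(chloroacetyl)oxy]propyl}benzoate | ClCC(=O)O[C@H](C)Cc1cc(OCc2ccccc2)cc(OCc2ccccc2)c1C(=O)O[C@@H](C)CC(=O)OCc1ccccc1 | intermediate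
19 | (2S)-4-(benzyloxy)-4-oxobutan-2-yl 2,4-bis(benzyloxy)-6-{(2R)-2-[(iodoacetyl)oxy]propyl}benzoate | ICC(=O)O[C@H](C)Cc1cc(OCc2ccccc2)cc(OCc2ccccc2)c1C(=O)O[C@@H](C)CC(=O)OCc1ccccc1 | intermediate
20 | iodozinc enolate (Reformatsky reagent) of 19, drawn carbon-bound (not isolated) | I[Zn]CC(=O)O[C@H](C)Cc1cc(OCc2ccccc2)cc(OCc2ccccc2)c1C(=O)O[C@@H](C)CC(=O)OCc1ccccc1 | intermediate
21 | (2S)-4-(benzyloxy)-4-oxobutan-2-yl 2,4-bis(benzyloxy)-6-[(2R)-2-({(3R)-3-{[(3R)-3,4-bis(benzyloxy)butanoyl]oxy}butanoyl}oxy)propyl]benzoate | C[C@H](CC(=O)O[C@H](C)Cc1cc(OCc2ccccc2)cc(OCc2ccccc2)c1C(=O)O[C@@H](C)CC(=O)OCc1ccccc1)OC(=O)C[C@@H](OCc1ccccc1)COCc1ccccc1 | intermediate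
22 | (3S)-3-({2,4-dihydroxy-6-[(2R)-2-({(3R)-3-{[(3R)-3,4-dihydroxybutanoyl]oxy}butanoyl}oxy)propyl]benzoyl}oxy)butanoic acid | C[C@H](CC(=O)O[C@H](C)Cc1cc(O)cc(O)c1C(=O)O[C@@H](C)CC(=O)O)OC(=O)C[C@@H](O)CO | target

Total step count: 14.
Longest linear sequence: 8 steps (6, 7, 8, 9, 11, 12, 13, 14), starting from 8 and 9.

Steps most likely to fail

Step 13.
- The risks are slow transfer of the zinc enolate to nickel, and protonation or self-condensation of the enolate.
- The enolate may also attack the acyl carbon of the activated ester.
- β-Hydride elimination at nickel, uncatalysed stereorandom substitution or weak catalyst control of the radical face could erode the coupling or its selectivity.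
- The fallback makes the same C–C bond by known chemistry and sets the centre afterwards.
- It sets out from 19. The zinc reagent 20 is added to acetaldehyde in a classical Reformatsky reaction to give the epimeric β-hydroxy ester F1.
- Dess–Martin oxidation gives the acetoacetate F2.
- Hydrogenation of this β-keto ester with a Ru-(R)-BINAP catalyst in CH2Cl2/i-PrOH gives the (R)-3-hydroxybutanoate F3.
- Steglich esterification of F3 with acid 5 (EDC, DMAP, CH2Cl2, 0 °C) comes back to the route at 21.

Step 11.
- The risks are elimination of the activated β-hydroxy ester to the crotonate, sluggish attack of the hindered carboxylate, and quaternisation of the phosphine by the chloroacetate.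
- The fallback changes from alkyl activation with inversion to acyl activation with retention.
- It sets out from 15, which is converted with 1-chloro-N,N,2-trimethylprop-1-en-1-amine under neutral conditions into the acid chloride F4.
- F4 acylates benzyl (S)-3-hydroxybutanoate F5, made from commercial (S)-3-hydroxybutanoic acid as in step 10, with pyridine and catalytic DMAP. This returns to the route at 18.

Step 5.
- The risks are reversal by loss of HCl, hydrolysis of the sensitive 1-chloroethyl ester on handling, and acid-induced loss of the 4-O-benzyl group with ring closure to the γ-lactone.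
- The fallback replaces addition to the enol ester by O-alkylation.
- It sets out from 5, whose caesium carboxylate (Cs2CO3, DMF, 0 °C → rt) is alkylated with 1-bromo-1-chloroethane, the bromide leaving selectively.
- It comes back at 7 and bypasses 6 (no new compound, F0).

Further compounds
F1 | step 13 | (2S)-4-(benzyloxy)-4-oxobutan-2-yl 2,4-bis(benzyloxy)-6-{(2R)-2-[(3-hydroxybutanoyl)oxy]propyl}benzoate, both epimers at the carbinol carbon | CC(O)CC(=O)O[C@H](C)Cc1cc(OCc2ccccc2)cc(OCc2ccccc2)c1C(=O)O[C@@H](C)CC(=O)OCc1ccccc1
F2 | step 13 | (2S)-4-(benzyloxy)-4-oxobutan-2-yl 2,4-bis(benzyloxy)-6-{(2R)-2-[(3-oxobutanoyl)oxy]propyl}benzoate | CC(=O)CC(=O)O[C@H](C)Cc1cc(OCc2ccccc2)cc(OCc2ccccc2)c1C(=O)O[C@@H](C)CC(=O)OCc1ccccc1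
F3 | step 13 | (2S)-4-(benzyloxy)-4-oxobutan-2-yl 2,4-bis(benzyloxy)-6-[(2R)-2-{[(3R)-3-hydroxybutanoyl]oxy}propyl]benzoate | C[C@@H](O)CC(=O)O[C@H](C)Cc1cc(OCc2ccccc2)cc(OCc2ccccc2)c1C(=O)O[C@@H](C)CC(=O)OCc1ccccc1
F4 | step 11 | 2,4-bis(benzyloxy)-6-{(2R)-2-[(chloroacetyl)oxy]propyl}benzoyl chloride | ClCC(=O)O[C@H](C)Cc1cc(OCc2ccccc2)cc(OCc2ccccc2)c1C(Cl)=O
F5 | step 11 | benzyl (S)-3-hydroxybutanoate | C[C@H](O)CC(=O)OCc1ccccc1
F0 | step 5 | none | none
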